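**Amounts read.** I counted each run's target as a fraction of the flask's charge. On its plateau from 0.833 min, cedar held 26.4 % of its own charge, which is 17.7 % of the flask's. From 0.500 min, oak held 12.8 % of its own charge, which is 19.2 % of the flask's. Oak's charge was 2.24 times cedar's, yet the two amounts nearly agree. Their mean, 18.4 %, I named the gas ration: the plateau of target read in cedar and oak, counted in the flask's charge.

all flasks: gas phase 170 mM (held)
- cedar: starting material 0.67 M (fed, over 25 s); run made earlier; the fed solution adds 0.20 times the starting volume
- oak: starting material 1.5 M (fed, over 25 s); run made earlier; the fed solution adds 0.20 times the starting volume
- flask: starting material 1.0 M (fed, over 25 s); the fed solution adds 0.20 times the starting volume; time 2.0 min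

| run | time / min | target / % | side product A / % | starting material / % |
|---|---|---|---|---|
| cedar | 0.417 | 22 | 62 | 10 |
| cedar | 0.833 | 27 | 73 | 1 |
| cedar | 1.33 | 27 | 73 | 0 |
| cedar | 1.50 | 23 | 74 | 0 |
| cedar | 2.00 | 28 | 71 | 1 |
| cedar | 2.50 | 27 | 70 | 2 |
| oak | 0.167 | 4 | 21 | 14 |
| oak | 0.500 | 12 | 80 | 6 |
| oak | 0.833 | 12 | 82 | 0 |
| oak | 1.33 | 13 | 83 | 2 |
| oak | 2.00 | 15 | 86 | 0 |
| oak | 2.50 | 12 | 83 | 0 |

(scatter of a reading: 1.5 percentage points)

- percent here means starting material units held: one side product B counts as two
- amounts are per litre of the starting volume; all of the dose is in the solution fed
- at the start none of the gas is dissolved
- on the list of suspects stand: gas phase <-> dissolved gas; starting material + dissolved gas -> target; starting material -> side product A; starting material + target -> side product B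
- the reaction counts as stopped when no species that holds the starting material changes by six tenths of a point or more over the second half of the time
- percentages count the whole charge, also what has not yet gone in

1. why nothing more happens at 2.0 min, or that something still does (all of the starting material has reacted / forward and back rates have come level / it is still moving)
2. how much target there is at 2.0 min, in percent of the starting material charged
3. how much side product A there is at 2.0 min, in percent of the starting material charged
4. amount of target if the flask were left three thousand times as long, in percent of the starting material charged

**The curve.** In that unit I drew the flask's target from both runs. It rises steeply, since oak stood at 6.00 % by 0.167 min and cedar at 14.7 % by 0.417 min, when the feed ended. The knee follows soon after, for oak had reached 18.0 % by 0.500 min. I therefore set the flask's level at the ration, with side products A and B sharing the remaining 81.6 %. At 2.00 min, starting material read 1 % in cedar and 0 % in oak. The one listed loss of target needs starting material, so I expected the flask's level to hold on long standing.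

**The forecast.** The forecast gave all of the starting material has reacted, 19 % of target, above my ration of 18.4 %, 80 % of side product A and 19 % on long standing, reasoning that “gas supply limits target formation”.

**The result.** The flask gave all of the starting material has reacted, with 19.9 % of target, 77.6 % of side product A and 19.9 % on long standing, so the ration fell 1.5 percentage points short.

    gas phase ⇌ dissolved gas, rate k1*(csat - [dissolved gas]) (kL = 0.0440 s⁻¹)
    starting material + dissolved gas → target (k = 4.10 M⁻¹ s⁻¹)
    starting material → side product A (k = 0.220 s⁻¹)
    starting material + target → side product B (k = 0.0420 M⁻¹ s⁻¹)

Gas transfer, the rate-limiting step on the way to target, was the main reason for the flask's side product A: with that bottleneck taken away, the flask's side product A fell from 77.6 % to 23.9 %. With a quarter of the flask's charge, the neighbour's ration comes to 73.8 % of its own charge. That neighbour stayed below this, ending with 42.8 % of target.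

All runs stem from a simulated flask for substances that don't exist; noise was put on by code.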